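**Plan**
- Retrosynthesis: the ketone is unmasked last from a dioxolane. The C3–H and C1'–H bonds go back to the exocyclic alkene of a (Z)-3-alkylidenephthalide (C1' = first chain carbon). The lactone is then cut at O2–C3 and at C1–C7a, releasing CO2 and an ortho-bromo aryl alkyne. That is cut at C7a–Br, at the propargylic C–C bond and at one C–C bond of the chain.
- Forward: a C4 + C9 Grignard coupling gives the C13 ketal bromide, which alkylates 3,5-dimethoxyphenylacetylene. The arene is brominated next to the alkyne, and the lactone ring (the only ring made) then arises in one operation from CO2.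
- Enabling feature: C7a is ortho to the C7 methoxy and para to the C5 methoxy, so bromine, then lithium, then CO2 go there. C3 sits on the adjacent ring carbon C3a, so with C3 at the alkyne oxidation level the carboxylate oxygen closes the ring O2–C1–C7a–C3a–C3 by 5-exo-dig attack.
- Stereochemistry: the single stereocentre C3 (S) comes from catalyst-controlled asymmetric hydrogenation of the C3=C1' enol-lactone alkene, which also removes the extra unsaturation.

Key step: step 4

Remark: the SMILES is read as (S) at C3 (O > C3a > chain > H); compounds 1, 2, 5 and CO2 are taken as commercial.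

**Step 1**
Reactants: 1 2-(2-bromoethyl)-2-methyl-1,3-dioxolane; 2 1,9-dibromononane
Product: 4 2-(11-bromoundecyl)-2-methyl-1,3-dioxolane, via Grignard reagent 3 (not isolated)
Conditions: 1, Mg, THF, 25–30 °C; then 2 (3 equiv), Li2CuCl4 (3 mol %), THF, −10 to 0 °C
Reagents that add atoms: none
Why: Copper-catalysed sp3–sp3 Grignard cross-coupling (Kochi coupling), in which the excess of dibromide should hold the reaction at mono-coupling and the ketal is inert to the Grignard reagent.

**Step 2**
Reactants: 5 1-ethynyl-3,5-dimethoxybenzene; 4 2-(11-bromoundecyl)-2-methyl-1,3-dioxolane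
Product: 7 2-[13-(3,5-dimethoxyphenyl)tridec-12-yn-1-yl]-2-methyl-1,3-dioxolane, via lithium acetylide 6 (not isolated)
Conditions: 5, n-BuLi, THF, −78 °C; then 4, NaI (10 mol %), DMPU, −78 to 50 °C
Reagents that add atoms: none
Why: SN2 alkylation of a lithium arylacetylide by a primary bromide (iodide formed in situ) in a dipolar cosolvent, the standard entry to aryl alkyl alkynes; no stereocentre is involved.

**Step 3**
Reactants: 7 2-[13-(3,5-dimethoxyphenyl)tridec-12-yn-1-yl]-2-methyl-1,3-dioxolane
Product: 8 2-[13-(2-bromo-3,5-dimethoxyphenyl)tridec-12-yn-1-yl]-2-methyl-1,3-dioxolane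
Conditions: NBS (1.0 equiv), MeCN, 0 °C to rt, dark
Reagents that add atoms: N-bromosuccinimide, O=C1CCC(=O)N1Br
Why: Electrophilic aromatic bromination, which in 1-substituted 3,5-dimethoxybenzenes should go to the position next to the 1-substituent (para to one methoxy, ortho to the other) and not to the more hindered site between the two methoxy groups; the two such positions are equivalent and no acid is formed that could open the ketal.

**Step 4**
Reactants: 8 2-[13-(2-bromo-3,5-dimethoxyphenyl)tridec-12-yn-1-yl]-2-methyl-1,3-dioxolane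
Product: 12 (Z)-5,7-dimethoxy-3-[12-(2-methyl-1,3-dioxolan-2-yl)dodecylidene]-2-benzofuran-1(3H)-one, via aryllithium 9 (not isolated), via lithium carboxylate 10 (not isolated), via alkynylbenzoic acid 11 (not isolated)
Conditions: n-BuLi (1.05 equiv), THF, −78 °C; CO2 (gas), −78 °C to rt; AcOH (1.0 equiv); then MeCN, DBU (30 mol %), 80 °C
Reagents that add atoms: carbon dioxide, O=C=O
Why: Bromine–lithium exchange at −78 °C turns the bromine-bearing carbon (the future C7a) into aryllithium 9, which adds to CO2 to make the aryl–carbonyl bond; after protonation to acid 11, DBU forms the amidinium carboxylate, whose oxygen adds anti across the neighbouring alkyne with proton delivery to the distal carbon, making the O2–C3 bond. The closest known reaction types are the carboxylation of aryllithiums with CO2 and the amidine-base-catalysed cycloisomerisation of 2-alkynylbenzoic acids to (Z)-3-ylidenephthalides. The lactone ring closes in the 5-exo-dig mode. No stereocentre is formed, but the anti addition fixes the exocyclic alkene as Z (chain cis to the ring oxygen), the single geometry wanted for the hydrogenation. The step needs 5-exo closure over 6-endo closure to an isocoumarin; this should be secured by the base-mediated mode without any π-acid and by both methoxy groups being meta to the alkyne-bearing carbon, so the proximal alkyne carbon has no cation-stabilising donor. It also needs exchange to outrun propargylic deprotonation, which the cold exchange of a bromide flanked by a methoxy group should ensure, with the ketone masked as a ketal.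

**Step 5**
Reactants: 12 (Z)-5,7-dimethoxy-3-[12-(2-methyl-1,3-dioxolan-2-yl)dodecylidene]-2-benzofuran-1(3H)-one
Product: 13 (3S)-5,7-dimethoxy-3-[12-(2-methyl-1,3-dioxolan-2-yl)dodecyl]-2-benzofuran-1(3H)-one
Conditions: [Ir(cod)(SpinPHOX)]BArF (1 mol %, ligand enantiomer that gives the (S) product), H2 (30 bar), CH2Cl2, rt
Reagents that add atoms: none
Why: Iridium–phosphine-oxazoline-catalysed asymmetric hydrogenation of a (Z)-3-alkylidenephthalide, a known route to 3-alkylphthalides, in which the chiral spiro P,N ligand selects the face of the enol-lactone alkene and so sets C3 as (S); the ligand enantiomer is fixed by correlation with (Z)-3-butylidenephthalide giving (S)-3-butylphthalide, which has the same priority pattern.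

**Step 6**
Reactants: 13 (3S)-5,7-dimethoxy-3-[12-(2-methyl-1,3-dioxolan-2-yl)dodecyl]-2-benzofuran-1(3H)-one
Product: 14 (3S)-5,7-dimethoxy-3-(13-oxotetradecyl)-2-benzofuran-1(3H)-one (CJ-13,108)
Conditions: 1 M HCl, THF, rt
Reagents that add atoms: water, O
Why: Acid-catalysed ketal hydrolysis, which the lactone should survive, and C3 should not ionise because both methoxy groups are meta to C3a.

**Compound list**
1 | 2-(2-bromoethyl)-2-methyl-1,3-dioxolane | CC1(CCBr)OCCO1 | starting material
2 | 1,9-dibromononane | BrCCCCCCCCCBr | starting material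
3 | [2-(2-methyl-1,3-dioxolan-2-yl)ethyl]magnesium bromide | CC1(CC[Mg]Br)OCCO1 | intermediate
4 | 2-(11-bromoundecyl)-2-methyl-1,3-dioxolane | CC1(CCCCCCCCCCCBr)OCCO1 | intermediate
5 | 1-ethynyl-3,5-dimethoxybenzene | COc1cc(OC)cc(C#C)c1 | starting material
6 | lithium (3,5-dimethoxyphenyl)acetylide | COc1cc(OC)cc(C#C[Li])c1 | intermediate
7 | 2-[13-(3,5-dimethoxyphenyl)tridec-12-yn-1-yl]-2-methyl-1,3-dioxolane | COc1cc(OC)cc(C#CCCCCCCCCCCCC2(C)OCCO2)c1 | intermediate
8 | 2-[13-(2-bromo-3,5-dimethoxyphenyl)tridec-12-yn-1-yl]-2-methyl-1,3-dioxolane | COc1cc(OC)c(Br)c(C#CCCCCCCCCCCCC2(C)OCCO2)c1 | intermediate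
9 | {2,4-dimethoxy-6-[13-(2-methyl-1,3-dioxolan-2-yl)tridec-1-yn-1-yl]phenyl}lithium | COc1cc(OC)c([Li])c(C#CCCCCCCCCCCCC2(C)OCCO2)c1 | intermediate
10 | lithium 2,4-dimethoxy-6-[13-(2-methyl-1,3-dioxolan-2-yl)tridec-1-yn-1-yl]benzoate | [Li+].COc1cc(OC)c(C(=O)[O-])c(C#CCCCCCCCCCCCC2(C)OCCO2)c1 | intermediate
11 | 2,4-dimethoxy-6-[13-(2-methyl-1,3-dioxolan-2-yl)tridec-1-yn-1-yl]benzoic acid | COc1cc(OC)c(C(=O)O)c(C#CCCCCCCCCCCCC2(C)OCCO2)c1 | intermediate
12 | (Z)-5,7-dimethoxy-3-[12-(2-methyl-1,3-dioxolan-2-yl)dodecylidene]-2-benzofuran-1(3H)-one | COc1cc(OC)c2C(=O)O/C(=C\CCCCCCCCCCCC3(C)OCCO3)c2c1 | intermediate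
13 | (3S)-5,7-dimethoxy-3-[12-(2-methyl-1,3-dioxolan-2-yl)dodecyl]-2-benzofuran-1(3H)-one | COc1cc(OC)c2c(c1)[C@H](CCCCCCCCCCCCC3(C)OCCO3)OC2=O | intermediate
14 | (3S)-5,7-dimethoxy-3-(13-oxotetradecyl)-2-benzofuran-1(3H)-one (CJ-13,108) | COc1cc(OC)c2c(c1)[C@H](CCCCCCCCCCCCC(C)=O)OC2=O | target

**Step count and risks**
Total steps: 6. Longest linear sequence: 6 steps (1 → 4 → 7 → 8 → 12 → 13 → 14).

Most likely to fail:

1. Step 4. The carboxylate may close through the distal alkyne carbon (6-endo, isocoumarin) in competition with 5-exo closure, or the aryllithium may be protonated before it meets CO2. Fallback (sets out from 4, comes back at 12): the aryl–alkyne bond is made last instead of the aryl–carboxyl bond. Bromide 4 is treated with lithium acetylide–ethylenediamine complex in DMSO to give 2-methyl-2-(tridec-12-yn-1-yl)-1,3-dioxolane F1. Commercial 1-bromo-3,5-dimethoxybenzene is formylated (POCl3, DMF, Vilsmeier) para to a methoxy group to give 2-bromo-4,6-dimethoxybenzaldehyde F2, and Pinnick oxidation (NaClO2, NaH2PO4, 2-methyl-2-butene) gives 2-bromo-4,6-dimethoxybenzoic acid F3. Tandem Sonogashira coupling and 5-exo-dig cyclisation of F3 with F1 (PdCl2(PPh3)2, CuI, Et3N, DMF, 80 °C), the classical copper–amine heteroannulation of 2-halobenzoic acids with 1-alkynes, should give 12.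

2. Step 5. Facial selectivity may be poor for an alkylidene with a long flexible chain, or the benzylic C–O bond may be hydrogenolysed. Fallback (sets out from 12, comes back at 13): the stereocentre is set by ketone reduction instead. Hydrolysis of the enol lactone of 12 (KOH, MeOH/H2O; ketal stable) gives 2,4-dimethoxy-6-[13-(2-methyl-1,3-dioxolan-2-yl)tridecanoyl]benzoic acid F4. Methylation (MeI, K2CO3, DMF) gives methyl 2,4-dimethoxy-6-[13-(2-methyl-1,3-dioxolan-2-yl)tridecanoyl]benzoate F5. Asymmetric transfer hydrogenation of the aryl ketone (RuCl(p-cymene)[(S,S)-TsDPEN], HCO2H/Et3N), a known route from 2-acylbenzoates to 3-substituted phthalides, should give the (S)-carbinol, which lactonises with retention to 13.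

3. Step 3. Bromination may occur between the two methoxy groups, a second bromine may enter, or bromine may add to the alkyne. Fallback (sets out from 4, comes back at 8): the bromine is placed before the alkyne exists. Commercial 3,5-dimethoxybenzaldehyde is brominated (NBS, MeCN) to 2-bromo-3,5-dimethoxybenzaldehyde F6, a regiochemistry that is well established. Ohira–Bestmann homologation (dimethyl (1-diazo-2-oxopropyl)phosphonate, K2CO3, MeOH) gives 2-bromo-1-ethynyl-3,5-dimethoxybenzene F7. Deprotonation with LiHMDS (no bromine–lithium exchange) and alkylation with 4 (NaI, THF/DMPU) should give 8.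

**Further compounds**
F1 | step 4 | 2-methyl-2-(tridec-12-yn-1-yl)-1,3-dioxolane | C#CCCCCCCCCCCCC1(C)OCCO1
F2 | step 4 | 2-bromo-4,6-dimethoxybenzaldehyde | COc1cc(Br)c(C=O)c(OC)c1
F3 | step 4 | 2-bromo-4,6-dimethoxybenzoic acid | COc1cc(Br)c(C(=O)O)c(OC)c1
F4 | step 5 | 2,4-dimethoxy-6-[13-(2-methyl-1,3-dioxolan-2-yl)tridecanoyl]benzoic acid | COc1cc(OC)c(C(=O)O)c(c1)C(=O)CCCCCCCCCCCCC2(C)OCCO2
F5 | step 5 | methyl 2,4-dimethoxy-6-[13-(2-methyl-1,3-dioxolan-2-yl)tridecanoyl]benzoate | COC(=O)c1c(OC)cc(OC)cc1C(=O)CCCCCCCCCCCCC2(C)OCCO2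
F6 | step 3 | 2-bromo-3,5-dimethoxybenzaldehyde | COc1cc(OC)c(Br)c(C=O)c1
F7 | step 3 | 2-bromo-1-ethynyl-3,5-dimethoxybenzene | COc1cc(OC)c(Br)c(C#C)c1
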